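The pyrrole is traced back to a 2,5-dihydropyrrole in which the C3–C4 bond of the ring, with the tricosyl chain on C3 and only hydrogen on C4 and C5, is an isolated alkene. Ring-closing metathesis makes that C3=C4 bond and the five-membered ring in one operation from an acyclic amino ester whose nitrogen carries an allyl group and whose C3 is a 1,1-disubstituted alkene bearing the chain. Nitrogen is protected as a tosylamide: it allows mild N-allylation, does not bind the catalyst, and departs as sulfinate in a one-step, base-induced aromatisation. The geminal alkene is brought in intact as an alkenyl Grignard reagent.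

Key step: step 5

Remark: the target is achiral; every intermediate with a stereocentre at C2 is handled as the racemate, because that centre becomes sp2 in the last step. Compounds 1, 2, 5 (cracked from its commercial polymer or methyl hemiacetal before use), 6 and 10 are taken as commercial.

Step 1
Reactants: 1 1-bromodocosane; 2 2,3-dibromoprop-1-ene
Product: 4 2-bromopentacos-1-ene, via docosylmagnesium bromide 3 (not isolated)
Conditions: Mg, THF, 50 °C; then 2 (1.3 equiv), CuI (5 mol %), THF, 0 °C to rt
Reagents that add atoms: none
Why: Copper-catalysed Grignard allylic substitution at the allylic C–Br of 2 should give the 2-bromo-1-alkene whether attack is SN2 or SN2', since both paths lead to the same product, while the vinylic bromide is inert under these conditions.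

Step 2
Reactants: 5 methyl glyoxylate; 6 p-toluenesulfonyl isocyanate
Product: 7 methyl (E)-2-(tosylimino)acetate
Conditions: AlCl3 (2 mol %), toluene, reflux; excess 5 and solvent removed in vacuo, used crude
Reagents that add atoms: none
Why: Carbonyl–isocyanate metathesis ([2+2] addition, then loss of CO2 from the oxazetidinone) is the standard entry to N-sulfonyl iminoacetates and is driven by gas evolution.

Step 3
Reactants: 4 2-bromopentacos-1-ene; 7 methyl (E)-2-(tosylimino)acetate
Product: 9 methyl 3-methylidene-2-(tosylamino)hexacosanoate (racemic), via pentacos-1-en-2-ylmagnesium bromide 8 (not isolated)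
Conditions: 4, Mg, THF, 55 °C; then added to 7 (1.3 equiv), THF–toluene, −40 °C; 1 M HCl
Reagents that add atoms: none
Why: 1,2-Addition of an alkenyl Grignard reagent to the N-sulfonyl imine, whose carbon is far more electrophilic than the ester carbonyl at low temperature, should give the sulfonamide, and the new C2 stereocentre is formed as a racemate by intent.

Step 4
Reactants: 9 methyl 3-methylidene-2-(tosylamino)hexacosanoate (racemic); 10 allyl bromide
Product: 11 methyl 2-[allyl(tosyl)amino]-3-methylidenehexacosanoate (racemic)
Conditions: K2CO3, DMF–THF, rt
Reagents that add atoms: none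
Why: SN2 N-alkylation of the sulfonamide anion, where the N–H is far more acidic than the C2–H, so K2CO3 should deprotonate nitrogen only and leave the 3-methylidene group in place.

Step 5
Reactants: 11 methyl 2-[allyl(tosyl)amino]-3-methylidenehexacosanoate (racemic)
Product: 12 methyl 1-tosyl-3-tricosyl-2,5-dihydro-1H-pyrrole-2-carboxylate (racemic)
Conditions: second-generation Grubbs catalyst RuCl2(=CHPh)(PCy3)(H2IMes) (5 mol %; H2IMes = 1,3-dimesitylimidazolidin-2-ylidene), 1,4-benzoquinone (10 mol %), CH2Cl2 (0.02 M), 40 °C
Reagents that add atoms: none
Why: Ring-closing olefin metathesis: the benzylidene of the catalyst exchanges onto the unhindered N-allyl alkene, the new metal alkylidene adds in an intramolecular [2+2] manner to the 1,1-disubstituted alkene at C3, and cycloreversion of the metallacyclobutane gives the C3=C4 bond with loss of ethene. The closest known reaction type is the closure of N-sulfonyl N-allyl 2-substituted-allyl amines to 3-substituted 3-pyrrolines with N-heterocyclic-carbene ruthenium catalysts. The five-membered ring closes by joining the internal allyl carbon (future C4) to the chain-bearing alkene carbon (C3), the only ring size the two alkene termini allow. No stereocentre is formed and the racemic C2 centre is untouched. The step needs ring closure to outrun intermolecular metathesis and alkene migration; dilution, the ease of five-membered ring formation, the non-coordinating sulfonamide nitrogen and benzoquinone as a scavenger of metal hydride species should secure this.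

Step 6
Reactants: 12 methyl 1-tosyl-3-tricosyl-2,5-dihydro-1H-pyrrole-2-carboxylate (racemic)
Product: 14 methyl 3-tricosyl-1H-pyrrole-2-carboxylate, via methyl 4-tricosyl-2H-pyrrole-5-carboxylate 13 (not isolated)
Conditions: DBU (3 equiv), THF, reflux
Reagents that add atoms: none
Why: Kenner-type aromatisation, in which DBU removes the acidic C2–H, the ester- and allyl-stabilised anion expels p-toluenesulfinate from nitrogen (E1cB) and the resulting 2H-pyrrole tautomerises to the aromatic 1H-pyrrole, erasing the C2 stereocentre.

Compound list
1 | 1-bromodocosane | CCCCCCCCCCCCCCCCCCCCCCBr | starting material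
2 | 2,3-dibromoprop-1-ene | C=C(Br)CBr | starting material
3 | docosylmagnesium bromide | CCCCCCCCCCCCCCCCCCCCCC[Mg]Br | intermediate (not isolated)
4 | 2-bromopentacos-1-ene | C=C(Br)CCCCCCCCCCCCCCCCCCCCCCC | intermediate
5 | methyl glyoxylate (methyl 2-oxoacetate) | COC(=O)C=O | starting material
6 | p-toluenesulfonyl isocyanate | Cc1ccc(cc1)S(=O)(=O)N=C=O | starting material
7 | methyl (E)-2-(tosylimino)acetate | COC(=O)/C=N/S(=O)(=O)c1ccc(C)cc1 | intermediate
8 | pentacos-1-en-2-ylmagnesium bromide | C=C([Mg]Br)CCCCCCCCCCCCCCCCCCCCCCC | intermediate (not isolated)
9 | methyl 3-methylidene-2-(tosylamino)hexacosanoate (racemic) | COC(=O)C(NS(=O)(=O)c1ccc(C)cc1)C(=C)CCCCCCCCCCCCCCCCCCCCCCC | intermediate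
10 | allyl bromide | C=CCBr | starting material
11 | methyl 2-[allyl(tosyl)amino]-3-methylidenehexacosanoate (racemic) | C=CCN(S(=O)(=O)c1ccc(C)cc1)C(C(=O)OC)C(=C)CCCCCCCCCCCCCCCCCCCCCCC | intermediate
12 | methyl 1-tosyl-3-tricosyl-2,5-dihydro-1H-pyrrole-2-carboxylate (racemic) | CCCCCCCCCCCCCCCCCCCCCCCC1=CCN(S(=O)(=O)c2ccc(C)cc2)C1C(=O)OC | intermediate
13 | methyl 4-tricosyl-2H-pyrrole-5-carboxylate | CCCCCCCCCCCCCCCCCCCCCCCC1=CCN=C1C(=O)OC | intermediate (not isolated)
14 | methyl 3-tricosyl-1H-pyrrole-2-carboxylate | CCCCCCCCCCCCCCCCCCCCCCCc1cc[nH]c1C(=O)OC | target

Total step count: 6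
Longest linear sequence: 5 steps (steps 1, 3, 4, 5, 6; step 2 is a one-step side branch that joins at step 3)

Steps most likely to fail

Step 5, ring-closing metathesis. The catalyst may couple two molecules through their N-allyl alkenes instead of closing the ring. Metal hydride species may also move the N-allyl double bond to an enamide that can no longer close onto the hindered geminal alkene. The fallback leaves metathesis and builds the pyrrole by cycloaddition. It sets out from 4: dehydrobromination with NaNH2 in liquid NH3–THF should give pentacos-1-yne F1. An Ag2CO3-catalysed formal [3+2] cycloaddition of F1 with commercial methyl isocyanoacetate (1,4-dioxane, 80 °C) is a known way from terminal alkynes to 3-substituted pyrrole-2-carboxylates. It places the alkyne substituent on C3 next to the ester and comes back to the route at 14.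

Step 3, addition of the alkenyl Grignard reagent to the imino ester. The reagent may attack the ester carbonyl or the imine nitrogen instead of the imine carbon, or the sensitive imine may oligomerise or hydrolyse before it is trapped. The fallback uses a carbamate glycine cation, for which carbon attack by alkenyl Grignard reagents is well established. It sets out from 8:
- Commercial methyl N-Boc-glycinate is brominated (NBS, light) to methyl 2-bromo-2-[(tert-butoxycarbonyl)amino]acetate F2.
- Et3N at −78 °C in THF converts F2 in the flask into methyl 2-[(tert-butoxycarbonyl)imino]acetate F3.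
- Addition of 8 to F3, then 1 M HCl, should give methyl 2-[(tert-butoxycarbonyl)amino]-3-methylidenehexacosanoate F4.
- TFA in CH2Cl2 removes the carbamate to give methyl 2-amino-3-methylidenehexacosanoate F5.
- TsCl with Et3N in CH2Cl2 sulfonylates F5, and the sequence comes back to the route at 9.

Step 6, base-induced aromatisation. Loss of sulfinate may stall at a double-bond isomer, or adventitious hydroxide may cleave the methyl ester under the basic conditions. The fallback aromatises by oxidation and removes the sulfonyl group afterwards. It sets out from 12: dehydrogenation with DDQ in toluene at 80 °C should give methyl 1-tosyl-3-tricosyl-1H-pyrrole-2-carboxylate F6. N-Desulfonylation of this electron-poor N-sulfonylpyrrole with TBAF in THF at 60 °C comes back to the route at 14.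

Further compounds
F1 | step 5 | pentacos-1-yne | C#CCCCCCCCCCCCCCCCCCCCCCCC
F2 | step 3 | methyl 2-bromo-2-[(tert-butoxycarbonyl)amino]acetate (racemic) | COC(=O)C(Br)NC(=O)OC(C)(C)C
F3 | step 3 | methyl 2-[(tert-butoxycarbonyl)imino]acetate (not isolated) | COC(=O)C=NC(=O)OC(C)(C)C
F4 | step 3 | methyl 2-[(tert-butoxycarbonyl)amino]-3-methylidenehexacosanoate (racemic) | COC(=O)C(NC(=O)OC(C)(C)C)C(=C)CCCCCCCCCCCCCCCCCCCCCCC
F5 | step 3 | methyl 2-amino-3-methylidenehexacosanoate (racemic) | COC(=O)C(N)C(=C)CCCCCCCCCCCCCCCCCCCCCCC
F6 | step 6 | methyl 1-tosyl-3-tricosyl-1H-pyrrole-2-carboxylate | CCCCCCCCCCCCCCCCCCCCCCCc1ccn(S(=O)(=O)c2ccc(C)cc2)c1C(=O)OC
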